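The flavone is cut at the C4–C4a bond of ring C. An intramolecular Friedel–Crafts acylation of a (Z)-β-aryloxyacrylic acid joins the carboxyl carbon (future C4) to C4a and so closes the pyranone ring in one operation. The step exploits the substitution of ring A: C4a lies between C8a, which carries the ring oxygen O1, and the methoxylated C5, while the only competing ortho carbon, C8, is the position at which 3,4-dimethoxyphenol brominates; a bromine there leaves C4a as the sole site of attack. The precursor is (Z)-3-(2-bromo-4,5-dimethoxyphenoxy)-3-(2,3,6-trimethoxyphenyl)acrylic acid, assembled by phenoxide addition to an arylpropiolate; the bromine is removed last.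

Key step: step 7

Remark: the conjugate addition of step 5 is drawn as the Z adduct expected from anti addition; any E isomer formed alongside is carried through steps 5 and 6, because the acid medium of step 7 interconverts the two.

Step 1
Reactants: 1 1,2,4-trimethoxybenzene
Product: 3 2,3,6-trimethoxybenzaldehyde, via (2,3,6-trimethoxyphenyl)lithium 2 (not isolated)
Conditions: n-BuLi (1.1 equiv), TMEDA, THF, 0 °C to rt; DMF, 0 °C; 1 M HCl
Reagents that add atoms: N,N-dimethylformamide, CN(C)C=O
Why: Directed ortho-metalation removes the proton at C3, the only position flanked by two methoxy groups, and the aryllithium is formylated by DMF, which places the aldehyde between the methoxy groups, whereas electrophilic (Vilsmeier) formylation would enter C5.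

Step 2
Reactants: 3 2,3,6-trimethoxybenzaldehyde
Product: 4 2-(2,2-dibromoethenyl)-1,3,4-trimethoxybenzene
Conditions: CBr4 (2 equiv), PPh3 (4 equiv), CH2Cl2, 0 °C
Reagents that add atoms: carbon tetrabromide, BrC(Br)(Br)Br
Why: Corey–Fuchs dibromo-olefination, a Wittig reaction of the ylide Ph3P=CBr2 that is reliable for hindered, electron-rich benzaldehydes.

Step 3
Reactants: 4 2-(2,2-dibromoethenyl)-1,3,4-trimethoxybenzene
Product: 6 methyl 3-(2,3,6-trimethoxyphenyl)prop-2-ynoate, via lithium (2,3,6-trimethoxyphenyl)ethynide 5 (not isolated)
Conditions: n-BuLi (2.1 equiv), THF, −78 °C to 0 °C; ClCO2Me (1.5 equiv), −78 °C to rt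
Reagents that add atoms: methyl chloroformate, COC(Cl)=O
Why: The second stage of the Corey–Fuchs sequence (bromine–lithium exchange, Fritsch–Buttenberg–Wiechell shift and deprotonation) should give the lithium acetylide, which is C-acylated by the chloroformate.

Step 4
Reactants: 7 3,4-dimethoxyphenol
Product: 8 2-bromo-4,5-dimethoxyphenol
Conditions: NBS (1.0 equiv), MeCN, −20 °C to 0 °C
Reagents that add atoms: N-bromosuccinimide, O=C1CCC(=O)N1Br
Why: Electrophilic aromatic bromination should go to C6 of the phenol, which is ortho to the hydroxyl, para to the 3-methoxy group and unhindered, whereas C2 is squeezed between two oxygen substituents.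

Step 5
Reactants: 6 methyl 3-(2,3,6-trimethoxyphenyl)prop-2-ynoate; 8 2-bromo-4,5-dimethoxyphenol
Product: 9 methyl (Z)-3-(2-bromo-4,5-dimethoxyphenoxy)-3-(2,3,6-trimethoxyphenyl)prop-2-enoate
Conditions: K2CO3 (0.3 equiv), DMF, 80 °C, N2
Reagents that add atoms: none
Why: Oxa-Michael addition of the phenoxide to the ynoate (first stage of the Ruhemann flavone synthesis) should proceed by anti addition across the triple bond, placing the aryloxy and ester groups cis.

Step 6
Reactants: 9 methyl (Z)-3-(2-bromo-4,5-dimethoxyphenoxy)-3-(2,3,6-trimethoxyphenyl)prop-2-enoate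
Product: 10 (Z)-3-(2-bromo-4,5-dimethoxyphenoxy)-3-(2,3,6-trimethoxyphenyl)prop-2-enoic acid
Conditions: LiOH·H2O (3 equiv), THF/MeOH/H2O, rt to 40 °C; 1 M HCl to pH 3, 0 °C
Reagents that add atoms: lithium hydroxide (aqueous), [Li+].[OH-]
Why: Saponification of the methyl ester (BAC2 acyl substitution) should leave the aryl bromide, the methyl ethers and the enol ether untouched, provided the acidification is done cold.

Step 7
Reactants: 10 (Z)-3-(2-bromo-4,5-dimethoxyphenoxy)-3-(2,3,6-trimethoxyphenyl)prop-2-enoic acid
Product: 12 8-bromo-5,6-dimethoxy-2-(2,3,6-trimethoxyphenyl)-4H-chromen-4-one, via acyl methanesulfonate 11 (not isolated)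
Conditions: P2O5/MeSO3H (1:10 w/w), rt to 40 °C; ice water
Reagents that add atoms: none
Why: The medium converts the acid into the mixed anhydride 11, which ionises to an acylium ion; this attacks the phenoxy-ring carbon between the ether oxygen and the adjacent methoxy group (future C4a), and loss of a proton restores aromaticity and leaves the C4–C4a bond. The closest known reaction type is the acid-mediated cyclisation of β-aryloxycinnamic acids to flavones (Ruhemann synthesis), an intramolecular Friedel–Crafts acylation. Ring C closes as a six-membered ring by electrophilic aromatic substitution, exo with respect to the acylium C–O multiple bond and endo with respect to the arene C4a–C8a bond. No stereocentre is formed; only the Z acid can reach the ring, and any E isomer should converge on it by reversible protonation of the enol ether at the α-carbon. The step needs acylation at the crowded ortho carbon instead of the open one (future C8): the bromine occupies C8, both ortho positions of ring B carry methoxy groups so no indenone can form, and the attacked carbon is activated by two ortho oxygen donors.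

Step 8
Reactants: 12 8-bromo-5,6-dimethoxy-2-(2,3,6-trimethoxyphenyl)-4H-chromen-4-one
Product: 13 5,6,2',3',6'-pentamethoxyflavone (5,6-dimethoxy-2-(2,3,6-trimethoxyphenyl)-4H-chromen-4-one)
Conditions: Pd(OAc)2 (5 mol %), PPh3 (20 mol %), HCO2Na (3 equiv), DMF, 100 °C
Reagents that add atoms: none
Why: Palladium-catalysed hydrodehalogenation, in which zerovalent palladium inserts into the C8–Br bond, formate replaces bromide and decarboxylates to an aryl palladium hydride, and reductive elimination forms C8–H; a homogeneous phosphine catalyst is chosen so that the C2–C3 double bond of ring C is not reduced.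

Compound list
1 | 1,2,4-trimethoxybenzene | COc1ccc(OC)c(OC)c1 | starting material
2 | (2,3,6-trimethoxyphenyl)lithium | [Li]c1c(OC)ccc(OC)c1OC | intermediate
3 | 2,3,6-trimethoxybenzaldehyde | O=Cc1c(OC)ccc(OC)c1OC | intermediate
4 | 2-(2,2-dibromoethenyl)-1,3,4-trimethoxybenzene | BrC(Br)=Cc1c(OC)ccc(OC)c1OC | intermediate
5 | lithium (2,3,6-trimethoxyphenyl)ethynide | [Li]C#Cc1c(OC)ccc(OC)c1OC | intermediate
6 | methyl 3-(2,3,6-trimethoxyphenyl)prop-2-ynoate | COC(=O)C#Cc1c(OC)ccc(OC)c1OC | intermediate
7 | 3,4-dimethoxyphenol | COc1ccc(O)cc1OC | starting material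
8 | 2-bromo-4,5-dimethoxyphenol | COc1cc(O)c(Br)cc1OC | intermediate
9 | methyl (Z)-3-(2-bromo-4,5-dimethoxyphenoxy)-3-(2,3,6-trimethoxyphenyl)prop-2-enoate | COC(=O)/C=C(\Oc1cc(OC)c(OC)cc1Br)c1c(OC)ccc(OC)c1OC | intermediate
10 | (Z)-3-(2-bromo-4,5-dimethoxyphenoxy)-3-(2,3,6-trimethoxyphenyl)prop-2-enoic acid | OC(=O)/C=C(\Oc1cc(OC)c(OC)cc1Br)c1c(OC)ccc(OC)c1OC | intermediate
11 | (Z)-3-(2-bromo-4,5-dimethoxyphenoxy)-3-(2,3,6-trimethoxyphenyl)prop-2-enoic methanesulfonic anhydride | CS(=O)(=O)OC(=O)/C=C(\Oc1cc(OC)c(OC)cc1Br)c1c(OC)ccc(OC)c1OC | intermediate
12 | 8-bromo-5,6-dimethoxy-2-(2,3,6-trimethoxyphenyl)-4H-chromen-4-one | COc1cc(Br)c2oc(-c3c(OC)ccc(OC)c3OC)cc(=O)c2c1OC | intermediate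
13 | 5,6,2',3',6'-pentamethoxyflavone | COc1ccc(OC)c(-c2cc(=O)c3c(OC)c(OC)ccc3o2)c1OC | target

Total step count: 8
Longest linear sequence: 7 steps (steps 1, 2, 3, 5, 6, 7, 8)

Steps most likely to fail

Step 7. The blocking bromine could be lost or could migrate by ipso protonation of the electron-rich ring in the strongly acidic medium, which would reopen the unhindered ortho carbon and divert acylation to the wrong regioisomer. The enol ether could also be cleaved before the ring closes. The fallback sets out from 8 and 3 and comes back to the route at 12, forming ring C through the O1–C2 bond instead. Phenol 8 would be C-acetylated at its only free ortho carbon with AcOH in BF3·OEt2 at 90 °C (boron-chelate-directed Friedel–Crafts acylation) to give 1-(3-bromo-2-hydroxy-5,6-dimethoxyphenyl)ethan-1-one F1. Claisen–Schmidt condensation of this ketone with aldehyde 3 (KOH, EtOH, rt) should give (E)-1-(3-bromo-2-hydroxy-5,6-dimethoxyphenyl)-3-(2,3,6-trimethoxyphenyl)prop-2-en-1-one F2. Oxidative cyclisation of the chalcone with catalytic I2 in DMSO at 130 °C should then deliver 12.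

Step 5. Conjugate addition could be too slow at a β-carbon that is shielded by two ortho methoxy groups and deactivated by the electron-rich ring, especially with a hindered, weakly nucleophilic ortho-bromophenoxide; forcing could cause reversal or decomposition. The fallback sets out from 6 (with 8) and comes back at 9, replacing the conjugate addition by a metal-catalysed C–O coupling. Hydroiodination of 6 with NaI in AcOH at 80 °C should give methyl (Z)-3-iodo-3-(2,3,6-trimethoxyphenyl)prop-2-enoate F3. An Ullmann-type vinylic coupling of this iodide with 8 (CuI, N,N-dimethylglycine, Cs2CO3, dioxane, 90 °C) should give 9 with retention of the double-bond geometry, the vinyl iodide reacting ahead of the aryl bromide.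

Step 8. The palladium hydride could reduce the C2–C3 double bond of ring C, or oxidative addition could stall at the hindered, electron-rich C8–Br bond. The fallback sets out from 12 and comes back at 13 by a radical chain reduction instead of palladium hydride chemistry: Bu3SnH with AIBN in toluene at 100 °C should abstract bromine and transfer hydrogen to the aryl radical without touching the enone; no new compound is made on the way.

Further compounds
F1 | step 7 | 1-(3-bromo-2-hydroxy-5,6-dimethoxyphenyl)ethan-1-one | CC(=O)c1c(O)c(Br)cc(OC)c1OC
F2 | step 7 | (E)-1-(3-bromo-2-hydroxy-5,6-dimethoxyphenyl)-3-(2,3,6-trimethoxyphenyl)prop-2-en-1-one | COc1ccc(OC)c(/C=C/C(=O)c2c(O)c(Br)cc(OC)c2OC)c1OC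
F3 | step 5 | methyl (Z)-3-iodo-3-(2,3,6-trimethoxyphenyl)prop-2-enoate | COC(=O)/C=C(\I)c1c(OC)ccc(OC)c1OC
F0 | step 8 | none | none
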